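**Retrosynthetic overview**
1. Target ⇒ desilylation and tert-butyl ester acidolysis of a protected precursor; the seven-membered lactone (ring C) is closed last by ring-closing metathesis of the vinyl group on ring A with a 2-(acyloxymethyl)acrylate.
2. The ester between the two halves comes from opening a spiro-epoxide on ring A at its CH2 carbon with the carboxylate of the right-hand acrylic acid, which also delivers the tertiary alcohol.
3. Ring A (cyclohexane, formed first): amine-catalysed Michael addition and aldol condensation to (R)-cryptone, then trans vinyl-cuprate addition, hydroxymethylation and sulfur-ylide epoxidation.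
4. Ring B (cyclohexene, formed second): ring-closing metathesis of a 1,7-diene built by Ireland–Claisen rearrangement of the isovalerate of an (S)-allylic alcohol (ketoreductase reduction of an enone) and a B-alkyl Suzuki coupling; side chain by Wittig olefination.
5. Order of ring formation: A (aldol) → B (metathesis) → C (metathesis).

Assumption: the SMILES is taken literally, so isopropyl and side chain are cis on the cyclohexene ring and trans on the cyclohexane ring, and the lactone is trans-fused.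

Abbreviations: TMS = trimethylsilyl; TBS = tert-butyldimethylsilyl; TIPS = triisopropylsilyl; TBSO-methyl / TIPSO-methyl = (silyloxy)methyl; DMAP = 4-(dimethylamino)pyridine; TEMPO = 2,2,6,6-tetramethylpiperidin-1-oxyl; 9-BBN = 9-borabicyclo[3.3.1]nonane; dppf = 1,1'-bis(diphenylphosphino)ferrocene; H2IMes = 1,3-dimesitylimidazolidin-2-ylidene; PCy3 = tricyclohexylphosphine.

**Ring A epoxide**

Step 1
Reactants: 1 3-methylbutanal; 2 but-3-en-2-one
Product: 3 (2R)-5-oxo-2-(propan-2-yl)hexanal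
Conditions: (R)-2-[methoxy(diphenyl)methyl]pyrrolidine (5 mol %), ethyl 3,4-dihydroxybenzoate (20 mol %), neat, 4 °C
Reagents that add atoms: none
Why: Enamine-catalysed asymmetric Michael addition; the enone is taken up on the enamine face away from the diarylmethyl group of the (R)-catalyst, which sets the (R) centre (about 90% ee).

Step 2
Reactants: 3 (2R)-5-oxo-2-(propan-2-yl)hexanal
Product: 4 (4R)-4-(propan-2-yl)cyclohex-2-en-1-one ((R)-cryptone)
Conditions: LiOH (0.1 equiv), iPrOH, 23 °C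
Reagents that add atoms: none
Why: Intramolecular aldol condensation of the methyl ketone onto the aldehyde closes ring A, and the mild base leaves the γ-stereocentre intact.

Step 3
Reactants: 4 (R)-cryptone; 5 vinylmagnesium bromide
Product: 6 trimethyl{[(3R,4R)-4-(propan-2-yl)-3-vinylcyclohex-1-en-1-yl]oxy}silane
Conditions: CuBr·SMe2 (10 mol %), Me3SiCl (2 equiv), THF, −78 °C; Et3N quench
Reagents that add atoms: chlorotrimethylsilane, C[Si](C)(C)Cl
Why: Copper-catalysed conjugate addition accelerated by Me3SiCl; vinyl adds anti to the neighbouring isopropyl group (trans) and the enolate is trapped regiospecifically as the silyl enol ether.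

Step 4
Reactants: 6 silyl enol ether
Product: 7 (2R,3R,4R)-2-(hydroxymethyl)-4-(propan-2-yl)-3-vinylcyclohexan-1-one
Conditions: aqueous formaldehyde (37 %), Yb(OTf)3 (10 mol %), THF/H2O, 23 °C
Reagents that add atoms: formaldehyde, C=O
Why: Lewis-acid-catalysed aqueous Mukaiyama aldol (hydroxymethylation); formaldehyde attacks anti to the adjacent vinyl group and the 2,3-trans all-equatorial ketone is also the thermodynamic isomer.

Step 5
Reactants: 7 hydroxy ketone
Product: 8 (2R,3R,4R)-4-(propan-2-yl)-2-(TBSO-methyl)-3-vinylcyclohexan-1-one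
Conditions: t-BuMe2SiCl, imidazole, CH2Cl2, 0 °C
Reagents that add atoms: tert-butyldimethylsilyl chloride, CC(C)(C)[Si](C)(C)Cl
Why: Silylation of the primary alcohol protects the β-hydroxy ketone against retro-aldol cleavage in the basic ylide step; no stereocentre is touched.

Step 6
Reactants: 8 silyloxy ketone
Product: 9 tert-butyl(dimethyl){[(3S,4R,5R,6R)-6-(propan-2-yl)-5-vinyl-1-oxaspiro[2.5]octan-4-yl]methoxy}silane
Conditions: Me3S+ I−, n-BuLi, THF, −10 → 0 °C
Reagents that add atoms: trimethylsulfonium iodide, C[S+](C)C.[I-]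
Why: Corey–Chaykovsky epoxidation; the small unstabilised sulfonium ylide adds irreversibly along the axial trajectory of the chair ketone, so the new CH2 is axial (cis to the CH2OTBS group) and the oxygen equatorial, which is the (S) spiro centre (minor epimer removed by chromatography).

**Right-hand acid (ring B)**

Step 7
Reactants: 10 (tert-butyldimethylsilyloxy)acetaldehyde; 11 1-(triphenylphosphoranylidene)propan-2-one
Product: 12 (3E)-5-(TBSO)pent-3-en-2-one
Conditions: CH2Cl2, 23 °C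
Reagents that add atoms: none
Why: Wittig olefination with a stabilised ylide gives the (E)-enone under thermodynamic control.

Step 8
Reactants: 12 (3E)-5-(TBSO)pent-3-en-2-one
Product: 13 (2S,3E)-5-(TBSO)pent-3-en-2-ol
Conditions: ketoreductase (Prelog-selective NADH-dependent alcohol dehydrogenase), NAD+ (1 mol %), iPrOH (10 vol %), phosphate buffer pH 7.0, 30 °C
Reagents that add atoms: none
Why: Enzymatic carbonyl reduction by a ketoreductase; hydride from NADH is delivered only to the Re face of the methyl ketone, giving the (S)-carbinol in >99% ee without touching the C=C bond.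

Step 9
Reactants: 13 (S)-allylic alcohol; 14 3-methylbutanoyl chloride
Product: 15 (2S,3E)-5-(TBSO)pent-3-en-2-yl 3-methylbutanoate
Conditions: pyridine, DMAP (5 mol %), CH2Cl2, 0 → 23 °C
Reagents that add atoms: none
Why: Acyl transfer (DMAP-catalysed esterification) with retention at the carbinol carbon.

Step 10
Reactants: 15 allylic isovalerate
Product: 18 (2R,3R,4E)-2-(propan-2-yl)-3-(TBSO-methyl)hex-4-enoic acid, via E-silyl ketene acetal 16 (not isolated), via trimethylsilyl ester 17 (not isolated)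
Conditions: LiN(iPr)2 (1.3 equiv), THF, −78 °C; Me3SiCl, −78 → 50 °C; aqueous citric acid
Reagents that add atoms: none
Why: Ireland–Claisen rearrangement; LiN(iPr)2 in THF gives the (E)-silyl ketene acetal, and the chair transition state with the carbinol methyl equatorial transfers the (S) chirality to C3 and sets C2 anti to it (E-alkene plus E-ketene acetal), giving the (2R,3R) acid that becomes the cis ring pattern.

Step 11
Reactants: 18 acid
Product: 19 (2R,3R,4E)-2-(propan-2-yl)-3-(TBSO-methyl)hex-4-en-1-ol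
Conditions: LiAlH4, Et2O, 0 → 23 °C; aqueous NaOH work-up
Reagents that add atoms: none
Why: Hydride reduction of the carboxylic acid to the primary alcohol; silyl ether and alkene are inert.

Step 12
Reactants: 19 alcohol
Product: 20 (2R,3R,4E)-2-(propan-2-yl)-3-(TBSO-methyl)hex-4-enal
Conditions: Dess–Martin periodinane, CH2Cl2, 0 → 23 °C
Reagents that add atoms: none
Why: Dess–Martin oxidation stops at the aldehyde under near-neutral conditions, so the α-stereocentre is not epimerised.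

Step 13
Reactants: 20 aldehyde
Product: 21 (3S,4R,5E)-3-(propan-2-yl)-4-(TBSO-methyl)hepta-1,5-diene
Conditions: Ph3PCH3 Br, KN(SiMe3)2, THF, 0 °C; then 20, −78 → 0 °C
Reagents that add atoms: methyltriphenylphosphonium bromide, C[P+](c1ccccc1)(c1ccccc1)c1ccccc1.[Br-]
Why: Wittig methylenation with the salt-free ylide is fast at low temperature and gives the terminal vinyl group without epimerisation.

Step 14
Reactants: 22 2-bromoprop-2-en-1-ol
Product: 23 [(2-bromoprop-2-en-1-yl)oxy]tri(propan-2-yl)silane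
Conditions: iPr3SiCl, imidazole, CH2Cl2, 23 °C
Reagents that add atoms: chlorotri(propan-2-yl)silane, CC(C)[Si](Cl)(C(C)C)C(C)C
Why: Silylation of the allylic alcohol.

Step 15
Reactants: 21 diene; 23 bromoallyl TIPS ether
Product: 25 (5R,6R,7E)-5-(propan-2-yl)-6-(TBSO-methyl)-2-(TIPSO-methyl)nona-1,7-diene, via B-alkyl-9-BBN borane 24 (not isolated)
Conditions: 9-BBN (1.2 equiv), THF, 0 → 23 °C; then 23, PdCl2(dppf) (5 mol %), K3PO4 (3 M in H2O), DMF, 50 °C
Reagents that add atoms: none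
Why: 9-BBN hydroborates only the monosubstituted alkene (anti-Markovnikov), and the B-alkyl Suzuki–Miyaura coupling joins the primary borane to the vinyl bromide without touching the stereocentres.

Step 16
Reactants: 25 1,7-diene
Product: 26 tert-butyl(dimethyl){[(1S,6R)-6-(propan-2-yl)-3-(TIPSO-methyl)cyclohex-2-en-1-yl]methoxy}silane
Conditions: (H2IMes)(PCy3)Cl2Ru=CHPh (second-generation Grubbs catalyst, 5 mol %), CH2Cl2 (5 mM), 40 °C
Reagents that add atoms: none
Why: Ring-closing metathesis closes ring B as a trisubstituted cyclohexene with loss of propene; the cis relation of the two ring stereocentres was fixed in step 10.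

Step 17
Reactants: 26 bis-silyl ether
Product: 27 [(1S,6R)-6-(propan-2-yl)-3-(TIPSO-methyl)cyclohex-2-en-1-yl]methanol
Conditions: pyridinium 4-toluenesulfonate (0.2 equiv), MeOH, 23 °C
Reagents that add atoms: none
Why: Acid-catalysed methanolysis cleaves the primary TBS ether far faster than the bulkier TIPS ether (selective desilylation).

Step 18
Reactants: 28 prop-2-en-1-yl (triphenylphosphoranylidene)acetate; 29 (chloromethoxy)tri(propan-2-yl)silane
Product: 31 prop-2-en-1-yl 2-(triphenylphosphoranylidene)-3-(TIPSO)propanoate, via phosphonium chloride 30 (not isolated)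
Conditions: CH2Cl2, 0 → 23 °C; then 1 M aqueous NaOH, 0 °C
Reagents that add atoms: none
Why: C-alkylation of the stabilised ylide by the reactive α-chloro ether, then deprotonation of the phosphonium salt to the new stabilised ylide.

Step 19
Reactants: 27 alcohol; 31 ylide
Product: 33 prop-2-en-1-yl (2E)-3-[(1S,6R)-6-(propan-2-yl)-3-(TIPSO-methyl)cyclohex-2-en-1-yl]-2-(TIPSO-methyl)prop-2-enoate, via cyclohexenecarbaldehyde 32 (not isolated)
Conditions: Dess–Martin periodinane, NaHCO3, CH2Cl2, 0 °C; then 31 (2 equiv) in the same flask, 23 → 40 °C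
Reagents that add atoms: none
Why: Dess–Martin oxidation with in-situ Wittig olefination; the stabilised ylide traps the epimerisable, doubly allylic aldehyde as it forms and gives the (E)-enoate (ester trans to the ring, CH2OTIPS cis to it) under thermodynamic control.

Step 20
Reactants: 33 allyl ester
Product: 34 (2E)-3-[(1S,6R)-6-(propan-2-yl)-3-(TIPSO-methyl)cyclohex-2-en-1-yl]-2-(TIPSO-methyl)prop-2-enoic acid
Conditions: Pd(PPh3)4 (5 mol %), morpholine (5 equiv), THF, 0 → 23 °C; dilute citric acid work-up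
Reagents that add atoms: none
Why: Tsuji–Trost deallylation; the π-allylpalladium complex from the allyl ester is intercepted by morpholine, freeing the acid under neutral conditions that leave the γ-stereocentre untouched.

**Union and end game**

Step 21
Reactants: 9 spiro-epoxide; 34 acid
Product: 35 [(1S,2R,3R,4R)-1-hydroxy-4-(propan-2-yl)-2-(TBSO-methyl)-3-vinylcyclohexyl]methyl ester of acid 34
Conditions: Cs2CO3 (0.3 equiv), DMF, 70 °C
Reagents that add atoms: none
Why: Base-catalysed epoxide opening by the carboxylate (SN2 at the CH2 terminus) joins the halves and keeps the C–O bond, hence the (S) configuration, of the tertiary carbinol; the few percent of material from ent-4 appear here as a separable diastereomer.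

Step 22
Reactants: 35 hydroxy ester
Product: 36 [(1S,2R,3R,4R)-1-hydroxy-2-(hydroxymethyl)-4-(propan-2-yl)-3-vinylcyclohexyl]methyl ester of acid 34
Conditions: pyridinium 4-toluenesulfonate (0.3 equiv), MeOH/CH2Cl2 1:1, 0 → 23 °C
Reagents that add atoms: none
Why: Selective acid-catalysed methanolysis of the primary TBS ether in the presence of the two TIPS ethers.

Step 23
Reactants: 36 diol
Product: 38 [(1S,2S,3R,4R)-2-carboxy-1-hydroxy-4-(propan-2-yl)-3-vinylcyclohexyl]methyl ester of acid 34, via formyl ester 37 (not isolated)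
Conditions: TEMPO (0.2 equiv), PhI(OAc)2 (2.5 equiv), MeCN/H2O 2:1, 23 °C
Reagents that add atoms: water, O
Why: Oxoammonium (TEMPO) oxidation takes the primary alcohol through the aldehyde hydrate to the acid and leaves the tertiary alcohol and the alkenes alone.

Step 24
Reactants: 38 acid; 39 tert-butyl 2-(bromomethyl)prop-2-enoate
Product: 40 [(1S,2S,3R,4R)-2-({[2-(tert-butoxycarbonyl)prop-2-en-1-yl]oxy}carbonyl)-1-hydroxy-4-(propan-2-yl)-3-vinylcyclohexyl]methyl ester of acid 34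
Conditions: KHCO3 (1.5 equiv), DMF, 23 °C
Reagents that add atoms: none
Why: O-alkylation of the carboxylate by the allylic bromide (SN2 or SN2', same product) avoids activating the hindered β-hydroxy acid.

Step 25
Reactants: 40 diene ester
Product: 41 tert-butyl (5aS,6R,9S,9aS)-9-[(acyloxy)methyl]-9-hydroxy-1-oxo-6-(propan-2-yl)-1,3,5a,6,7,8,9,9a-octahydro-2-benzoxepine-4-carboxylate (acyl = acyl group of 34)
Conditions: (H2IMes)Cl2Ru=CH(C6H4-2-OiPr) (second-generation Hoveyda–Grubbs catalyst, 10 mol %), 1,4-benzoquinone (20 mol %), toluene (2 mM), 80 °C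
Reagents that add atoms: none
Why: Ring-closing metathesis between the vinyl group and the 1,1-disubstituted acrylate closes the seven-membered lactone (ring C) with loss of ethene; the trans-diequatorial substituents pre-organise the chain and the ring enforces the alkene geometry.

Step 26
Reactants: 41 bis-TIPS lactone
Product: 42 tert-butyl (5aS,6R,9S,9aS)-9-hydroxy-9-({[(2E)-2-(hydroxymethyl)-3-[(1S,6R)-3-(hydroxymethyl)-6-(propan-2-yl)cyclohex-2-en-1-yl]prop-2-enoyl]oxy}methyl)-1-oxo-6-(propan-2-yl)-1,3,5a,6,7,8,9,9a-octahydro-2-benzoxepine-4-carboxylate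
Conditions: HF·pyridine, pyridine, THF, 0 → 23 °C
Reagents that add atoms: none
Why: Fluoride-induced desilylation (Si–F bond formation) frees both primary allylic alcohols; the esters, the lactone and the tert-butyl ester are stable.

Step 27
Reactants: 42 tert-butyl ester
Product: 43 (5aS,6R,9S,9aS)-9-hydroxy-9-({[(2E)-2-(hydroxymethyl)-3-[(1S,6R)-3-(hydroxymethyl)-6-(propan-2-yl)cyclohex-2-en-1-yl]prop-2-enoyl]oxy}methyl)-1-oxo-6-(propan-2-yl)-1,3,5a,6,7,8,9,9a-octahydro-2-benzoxepine-4-carboxylic acid (target)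
Conditions: CF3CO2H/CH2Cl2 1:4, 0 °C
Reagents that add atoms: none
Why: Acidolysis of the tert-butyl ester by the E1 path (loss of 2-methylpropene) frees the acid without base or nucleophile, which the 2-(acyloxymethyl)acrylate lactone would not tolerate.

**Compound list**

1 | 3-methylbutanal | CC(C)CC=O | starting material
2 | but-3-en-2-one | CC(=O)C=C | starting material
3 | (2R)-5-oxo-2-(propan-2-yl)hexanal | CC(C)[C@@H](CCC(C)=O)C=O | intermediate
4 | (4R)-4-(propan-2-yl)cyclohex-2-en-1-one | CC(C)[C@H]1CCC(=O)C=C1 | intermediate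
5 | vinylmagnesium bromide | C=C[Mg]Br | starting material
6 | trimethyl{[(3R,4R)-4-(propan-2-yl)-3-vinylcyclohex-1-en-1-yl]oxy}silane (vinyl trans to isopropyl) | CC(C)[C@H]1CCC(O[Si](C)(C)C)=C[C@@H]1C=C | intermediate
7 | (2R,3R,4R)-2-(hydroxymethyl)-4-(propan-2-yl)-3-vinylcyclohexan-1-one (all-trans) | CC(C)[C@H]1CCC(=O)[C@@H](CO)[C@@H]1C=C | intermediate
8 | (2R,3R,4R)-2-({[tert-butyl(dimethyl)silyl]oxy}methyl)-4-(propan-2-yl)-3-vinylcyclohexan-1-one | CC(C)[C@H]1CCC(=O)[C@@H](CO[Si](C)(C)C(C)(C)C)[C@@H]1C=C | intermediate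
9 | tert-butyl(dimethyl){[(3S,4R,5R,6R)-6-(propan-2-yl)-5-vinyl-1-oxaspiro[2.5]octan-4-yl]methoxy}silane (epoxide CH2 axial, O equatorial) | CC(C)[C@H]1CC[C@@]2(CO2)[C@@H](CO[Si](C)(C)C(C)(C)C)[C@@H]1C=C | intermediate
10 | {[tert-butyl(dimethyl)silyl]oxy}acetaldehyde | CC(C)(C)[Si](C)(C)OCC=O | starting material
11 | 1-(triphenylphosphoranylidene)propan-2-one | CC(=O)C=P(c1ccccc1)(c1ccccc1)c1ccccc1 | starting material
12 | (3E)-5-{[tert-butyl(dimethyl)silyl]oxy}pent-3-en-2-one | CC(=O)/C=C/CO[Si](C)(C)C(C)(C)C | intermediate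
13 | (2S,3E)-5-{[tert-butyl(dimethyl)silyl]oxy}pent-3-en-2-ol | C[C@H](O)/C=C/CO[Si](C)(C)C(C)(C)C | intermediate
14 | 3-methylbutanoyl chloride | CC(C)CC(=O)Cl | starting material
15 | (2S,3E)-5-{[tert-butyl(dimethyl)silyl]oxy}pent-3-en-2-yl 3-methylbutanoate | CC(C)CC(=O)O[C@@H](C)/C=C/CO[Si](C)(C)C(C)(C)C | intermediate
16 | {[(1E)-3-methyl-1-{[(2S,3E)-5-(TBSO)pent-3-en-2-yl]oxy}but-1-en-1-yl]oxy}trimethylsilane (isopropyl trans to OTMS) | CC(C)/C=C(/O[Si](C)(C)C)O[C@@H](C)/C=C/CO[Si](C)(C)C(C)(C)C | intermediate (not isolated)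
17 | trimethylsilyl (2R,3R,4E)-2-(propan-2-yl)-3-(TBSO-methyl)hex-4-enoate | C[Si](C)(C)OC(=O)[C@H](C(C)C)[C@H](CO[Si](C)(C)C(C)(C)C)/C=C/C | intermediate (not isolated)
18 | (2R,3R,4E)-3-({[tert-butyl(dimethyl)silyl]oxy}methyl)-2-(propan-2-yl)hex-4-enoic acid | OC(=O)[C@H](C(C)C)[C@H](CO[Si](C)(C)C(C)(C)C)/C=C/C | intermediate
19 | (2R,3R,4E)-3-({[tert-butyl(dimethyl)silyl]oxy}methyl)-2-(propan-2-yl)hex-4-en-1-ol | OC[C@H](C(C)C)[C@H](CO[Si](C)(C)C(C)(C)C)/C=C/C | intermediate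
20 | (2R,3R,4E)-3-({[tert-butyl(dimethyl)silyl]oxy}methyl)-2-(propan-2-yl)hex-4-enal | O=C[C@H](C(C)C)[C@H](CO[Si](C)(C)C(C)(C)C)/C=C/C | intermediate
21 | (3S,4R,5E)-4-({[tert-butyl(dimethyl)silyl]oxy}methyl)-3-(propan-2-yl)hepta-1,5-diene | C=C[C@H](C(C)C)[C@H](CO[Si](C)(C)C(C)(C)C)/C=C/C | intermediate
22 | 2-bromoprop-2-en-1-ol | OCC(Br)=C | starting material
23 | [(2-bromoprop-2-en-1-yl)oxy]tri(propan-2-yl)silane | C=C(Br)CO[Si](C(C)C)(C(C)C)C(C)C | intermediate
24 | 9-[(3R,4R,5E)-3-(propan-2-yl)-4-(TBSO-methyl)hept-5-en-1-yl]-9-borabicyclo[3.3.1]nonane | C1CCC2CCCC1B2CC[C@H](C(C)C)[C@H](CO[Si](C)(C)C(C)(C)C)/C=C/C | intermediate (not isolated)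
25 | (5R,6R,7E)-6-({[tert-butyl(dimethyl)silyl]oxy}methyl)-5-(propan-2-yl)-2-({[tri(propan-2-yl)silyl]oxy}methyl)nona-1,7-diene | C=C(CO[Si](C(C)C)(C(C)C)C(C)C)CC[C@H](C(C)C)[C@H](CO[Si](C)(C)C(C)(C)C)/C=C/C | intermediate
26 | tert-butyl(dimethyl){[(1S,6R)-6-(propan-2-yl)-3-({[tri(propan-2-yl)silyl]oxy}methyl)cyclohex-2-en-1-yl]methoxy}silane (cis) | CC(C)(C)[Si](C)(C)OC[C@@H]1C=C(CO[Si](C(C)C)(C(C)C)C(C)C)CC[C@@H]1C(C)C | intermediate
27 | [(1S,6R)-6-(propan-2-yl)-3-({[tri(propan-2-yl)silyl]oxy}methyl)cyclohex-2-en-1-yl]methanol | OC[C@@H]1C=C(CO[Si](C(C)C)(C(C)C)C(C)C)CC[C@@H]1C(C)C | intermediate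
28 | prop-2-en-1-yl (triphenylphosphoranylidene)acetate | C=CCOC(=O)C=P(c1ccccc1)(c1ccccc1)c1ccccc1 | starting material
29 | (chloromethoxy)tri(propan-2-yl)silane | ClCO[Si](C(C)C)(C(C)C)C(C)C | starting material
30 | {1-[(prop-2-en-1-yloxy)carbonyl]-2-{[tri(propan-2-yl)silyl]oxy}ethyl}triphenylphosphonium chloride | C=CCOC(=O)C(CO[Si](C(C)C)(C(C)C)C(C)C)[P+](c1ccccc1)(c1ccccc1)c1ccccc1.[Cl-] | intermediate (not isolated)
31 | prop-2-en-1-yl 2-(triphenylphosphoranylidene)-3-{[tri(propan-2-yl)silyl]oxy}propanoate | C=CCOC(=O)C(CO[Si](C(C)C)(C(C)C)C(C)C)=P(c1ccccc1)(c1ccccc1)c1ccccc1 | intermediate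
32 | (1S,6R)-6-(propan-2-yl)-3-({[tri(propan-2-yl)silyl]oxy}methyl)cyclohex-2-ene-1-carbaldehyde | O=C[C@@H]1C=C(CO[Si](C(C)C)(C(C)C)C(C)C)CC[C@@H]1C(C)C | intermediate (not isolated)
33 | prop-2-en-1-yl (2E)-3-[(1S,6R)-6-(propan-2-yl)-3-(TIPSO-methyl)cyclohex-2-en-1-yl]-2-(TIPSO-methyl)prop-2-enoate | C=CCOC(=O)/C(=C/[C@@H]1C=C(CO[Si](C(C)C)(C(C)C)C(C)C)CC[C@@H]1C(C)C)CO[Si](C(C)C)(C(C)C)C(C)C | intermediate
34 | (2E)-3-[(1S,6R)-6-(propan-2-yl)-3-(TIPSO-methyl)cyclohex-2-en-1-yl]-2-(TIPSO-methyl)prop-2-enoic acid | OC(=O)/C(=C/[C@@H]1C=C(CO[Si](C(C)C)(C(C)C)C(C)C)CC[C@@H]1C(C)C)CO[Si](C(C)C)(C(C)C)C(C)C | intermediate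
35 | [(1S,2R,3R,4R)-1-hydroxy-4-(propan-2-yl)-2-(TBSO-methyl)-3-vinylcyclohexyl]methyl ester of acid 34 | CC(C)[C@H]1CC[C@@](O)(COC(=O)/C(=C/[C@@H]2C=C(CO[Si](C(C)C)(C(C)C)C(C)C)CC[C@@H]2C(C)C)CO[Si](C(C)C)(C(C)C)C(C)C)[C@@H](CO[Si](C)(C)C(C)(C)C)[C@@H]1C=C | intermediate
36 | [(1S,2R,3R,4R)-1-hydroxy-2-(hydroxymethyl)-4-(propan-2-yl)-3-vinylcyclohexyl]methyl ester of acid 34 | CC(C)[C@H]1CC[C@@](O)(COC(=O)/C(=C/[C@@H]2C=C(CO[Si](C(C)C)(C(C)C)C(C)C)CC[C@@H]2C(C)C)CO[Si](C(C)C)(C(C)C)C(C)C)[C@@H](CO)[C@@H]1C=C | intermediate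
37 | [(1S,2S,3R,4R)-2-formyl-1-hydroxy-4-(propan-2-yl)-3-vinylcyclohexyl]methyl ester of acid 34 | CC(C)[C@H]1CC[C@@](O)(COC(=O)/C(=C/[C@@H]2C=C(CO[Si](C(C)C)(C(C)C)C(C)C)CC[C@@H]2C(C)C)CO[Si](C(C)C)(C(C)C)C(C)C)[C@@H](C=O)[C@@H]1C=C | intermediate (not isolated)
38 | [(1S,2S,3R,4R)-2-carboxy-1-hydroxy-4-(propan-2-yl)-3-vinylcyclohexyl]methyl ester of acid 34 | CC(C)[C@H]1CC[C@@](O)(COC(=O)/C(=C/[C@@H]2C=C(CO[Si](C(C)C)(C(C)C)C(C)C)CC[C@@H]2C(C)C)CO[Si](C(C)C)(C(C)C)C(C)C)[C@@H](C(=O)O)[C@@H]1C=C | intermediate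
39 | tert-butyl 2-(bromomethyl)prop-2-enoate | C=C(CBr)C(=O)OC(C)(C)C | starting material
40 | [(1S,2S,3R,4R)-2-({[2-(tert-butoxycarbonyl)prop-2-en-1-yl]oxy}carbonyl)-1-hydroxy-4-(propan-2-yl)-3-vinylcyclohexyl]methyl ester of acid 34 | CC(C)[C@H]1CC[C@@](O)(COC(=O)/C(=C/[C@@H]2C=C(CO[Si](C(C)C)(C(C)C)C(C)C)CC[C@@H]2C(C)C)CO[Si](C(C)C)(C(C)C)C(C)C)[C@@H](C(=O)OCC(=C)C(=O)OC(C)(C)C)[C@@H]1C=C | intermediate
41 | tert-butyl (5aS,6R,9S,9aS)-9-hydroxy-1-oxo-6-(propan-2-yl)-9-[(acyloxy)methyl]-1,3,5a,6,7,8,9,9a-octahydro-2-benzoxepine-4-carboxylate, acyl = acyl group of 34 | CC(C)[C@H]1CC[C@@](O)(COC(=O)/C(=C/[C@@H]2C=C(CO[Si](C(C)C)(C(C)C)C(C)C)CC[C@@H]2C(C)C)CO[Si](C(C)C)(C(C)C)C(C)C)[C@H]3C(=O)OCC(C(=O)OC(C)(C)C)=C[C@H]13 | intermediate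
42 | tert-butyl ester of the target (both ring-B-side primary alcohols free) | CC(C)[C@H]1CC[C@@](O)(COC(=O)/C(=C/[C@@H]2C=C(CO)CC[C@@H]2C(C)C)CO)[C@H]3C(=O)OCC(C(=O)OC(C)(C)C)=C[C@H]13 | intermediate
43 | (5aS,6R,9S,9aS)-9-hydroxy-9-({[(2E)-2-(hydroxymethyl)-3-[(1S,6R)-3-(hydroxymethyl)-6-(propan-2-yl)cyclohex-2-en-1-yl]prop-2-enoyl]oxy}methyl)-1-oxo-6-(propan-2-yl)-1,3,5a,6,7,8,9,9a-octahydro-2-benzoxepine-4-carboxylic acid | CC(C)[C@H]1CC[C@@](O)(COC(=O)/C(=C/[C@@H]2C=C(CO)CC[C@@H]2C(C)C)CO)[C@H]2C(=O)OCC(C(=O)O)=C[C@H]12 | target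

**Step count and risks**

Total: 27 steps (6 to epoxide 9, 14 to acid 34 including two reagent preparations, 7 after the union). Longest linear sequence: 19 steps (7–13, 15–17, 19–27).

Three steps most likely to fail:

Step 19. The cis, doubly allylic aldehyde 32 may epimerise or move into conjugation before the hindered ylide 31 reacts. The fallback sets out from 27 and comes back at 33. 27 is oxidised as before, and the cold solution of 32 is added at −78 °C to the α-aluminated acrylate made from prop-2-en-1-yl prop-2-ynoate, i-Bu2AlH and N-methylmorpholine N-oxide in THF. This fast 1,2-addition gives the Baylis–Hillman-type carbinol F1 (both carbinol epimers, of no consequence). Ph3SiOReO3 (2 mol %, Et2O, 0 °C) then moves the hydroxyl by a 1,3-allylic transposition to the more substituted, conjugated primary allylic alcohol F2 with the ring trans to the ester. iPr3SiCl and imidazole convert it into 33.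

Step 21. The bulky carboxylate of 34 may open the neopentyl-like epoxide too slowly at a temperature the acid tolerates. The fallback sets out from 9 and comes back at 35, replacing the alkylative union by an acylation. CsOAc/AcOH in DMF at 90 °C opens 9 to the hydroxy acetate F3, and K2CO3 in MeOH gives the diol F4. Its primary hydroxyl alone is acylated by the mixed anhydride of 34 (2,4,6-trichlorobenzoyl chloride, Et3N, toluene; then DMAP, 0 °C), giving 35.

Step 25. The vinyl group is hindered, the acrylate is electron-poor and 1,1-disubstituted, and ruthenium hydrides could move the doubly allylic alkene of ring B. The fallback sets out from 9 and comes back at 42, building ring C by olefination and lactonisation instead of metathesis: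
- Ozonolysis of 9 (O3, CH2Cl2/MeOH, −78 °C; PPh3) gives the aldehyde F5.
- Wittig reaction with the tert-butyl ylide F6 (from tert-butyl (triphenylphosphoranylidene)acetate and 29 as in step 18) gives the (E)-enoate F7.
- Epoxide opening with 34 as in step 21 gives the ester F8.
- TBS removal as in step 22 gives the alcohol F9, and oxidation as in step 23 gives the acid F10.
- HF·pyridine removes all three TIPS groups to give the seco acid F11.
- 2-Methyl-6-nitrobenzoic anhydride and DMAP at high dilution close only the seven-membered lactone (the competing nine-membered and macrocyclic lactones form far more slowly), giving 42.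

**Further compounds**

F1 | step 19 | prop-2-en-1-yl 2-{hydroxy[(1S,6R)-6-(propan-2-yl)-3-(TIPSO-methyl)cyclohex-2-en-1-yl]methyl}prop-2-enoate (both carbinol epimers) | C=CCOC(=O)C(=C)C(O)[C@@H]1C=C(CO[Si](C(C)C)(C(C)C)C(C)C)CC[C@@H]1C(C)C
F2 | step 19 | prop-2-en-1-yl (2E)-2-(hydroxymethyl)-3-[(1S,6R)-6-(propan-2-yl)-3-(TIPSO-methyl)cyclohex-2-en-1-yl]prop-2-enoate | C=CCOC(=O)/C(=C/[C@@H]1C=C(CO[Si](C(C)C)(C(C)C)C(C)C)CC[C@@H]1C(C)C)CO
F3 | step 21 | [(1S,2R,3R,4R)-1-hydroxy-4-(propan-2-yl)-2-(TBSO-methyl)-3-vinylcyclohexyl]methyl acetate | CC(C)[C@H]1CC[C@@](O)(COC(C)=O)[C@@H](CO[Si](C)(C)C(C)(C)C)[C@@H]1C=C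
F4 | step 21 | (1S,2R,3R,4R)-1-(hydroxymethyl)-4-(propan-2-yl)-2-(TBSO-methyl)-3-vinylcyclohexan-1-ol | CC(C)[C@H]1CC[C@@](O)(CO)[C@@H](CO[Si](C)(C)C(C)(C)C)[C@@H]1C=C
F5 | step 25 | (3S,4R,5R,6R)-6-(propan-2-yl)-4-(TBSO-methyl)-1-oxaspiro[2.5]octane-5-carbaldehyde | CC(C)[C@H]1CC[C@@]2(CO2)[C@@H](CO[Si](C)(C)C(C)(C)C)[C@@H]1C=O
F6 | step 25 | tert-butyl 2-(triphenylphosphoranylidene)-3-{[tri(propan-2-yl)silyl]oxy}propanoate | CC(C)(C)OC(=O)C(CO[Si](C(C)C)(C(C)C)C(C)C)=P(c1ccccc1)(c1ccccc1)c1ccccc1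
F7 | step 25 | tert-butyl (2E)-3-[(3S,4R,5S,6R)-6-(propan-2-yl)-4-(TBSO-methyl)-1-oxaspiro[2.5]octan-5-yl]-2-(TIPSO-methyl)prop-2-enoate | CC(C)[C@H]1CC[C@@]2(CO2)[C@@H](CO[Si](C)(C)C(C)(C)C)[C@@H]1/C=C(\CO[Si](C(C)C)(C(C)C)C(C)C)C(=O)OC(C)(C)C
F8 | step 25 | [(1S,2R,3S,4R)-3-[(1E)-3-tert-butoxy-3-oxo-2-(TIPSO-methyl)prop-1-en-1-yl]-1-hydroxy-4-(propan-2-yl)-2-(TBSO-methyl)cyclohexyl]methyl ester of acid 34 | CC(C)[C@H]1CC[C@@](O)(COC(=O)/C(=C/[C@@H]2C=C(CO[Si](C(C)C)(C(C)C)C(C)C)CC[C@@H]2C(C)C)CO[Si](C(C)C)(C(C)C)C(C)C)[C@@H](CO[Si](C)(C)C(C)(C)C)[C@@H]1/C=C(\CO[Si](C(C)C)(C(C)C)C(C)C)C(=O)OC(C)(C)C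
F9 | step 25 | the 2-(hydroxymethyl) analogue of F8, (1S,2R,3S,4R) | CC(C)[C@H]1CC[C@@](O)(COC(=O)/C(=C/[C@@H]2C=C(CO[Si](C(C)C)(C(C)C)C(C)C)CC[C@@H]2C(C)C)CO[Si](C(C)C)(C(C)C)C(C)C)[C@@H](CO)[C@@H]1/C=C(\CO[Si](C(C)C)(C(C)C)C(C)C)C(=O)OC(C)(C)C
F10 | step 25 | the 2-carboxy analogue of F8, (1S,2S,3S,4R) | CC(C)[C@H]1CC[C@@](O)(COC(=O)/C(=C/[C@@H]2C=C(CO[Si](C(C)C)(C(C)C)C(C)C)CC[C@@H]2C(C)C)CO[Si](C(C)C)(C(C)C)C(C)C)[C@@H](C(=O)O)[C@@H]1/C=C(\CO[Si](C(C)C)(C(C)C)C(C)C)C(=O)OC(C)(C)C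
F11 | step 25 | seco acid of 42 (2-carboxy, three free CH2OH groups, tert-butyl ester kept), (1S,2S,3S,4R) | CC(C)[C@H]1CC[C@@](O)(COC(=O)/C(=C/[C@@H]2C=C(CO)CC[C@@H]2C(C)C)CO)[C@@H](C(=O)O)[C@@H]1/C=C(\CO)C(=O)OC(C)(C)C
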